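The 22-membered lactone is cut at C6–C7, the two epoxide carbons, which are flanked by the C5 and C8 carbinols so that C5–C8 has local twofold symmetry and lies far from the Z C2=C3 enoate. This bond is made as a C6≡C7 triple bond by ring-closing alkyne metathesis of an open-chain ester diyne whose two methyl-capped alkynes each carry a propargylic TBS ether. One operation closes the macrocycle and installs a masked form of the trans-epoxide. The diyne comes from Z-selective Ando olefination between a C7–C22 phosphonoacetate and a C3–C6 aldehyde. Trans-hydrosilylation/protodesilylation, Shi epoxidation and desilylation complete the target.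

Key step: step 12

Remarks: atoms carry the target numbering (C1 lactone carbonyl, C2=C3, C5 and C8 carbinols, C6/C7 epoxide, C21 ring carbinol, C22 methyl). The target is 2Z,5S,6R,7R,8S,21R, and diyne 19 and cycloalkyne 20 (5S,8S,21R, 2Z) were checked against it. In the bis-silyl epoxide 24 the C6/C7 descriptors read S,S for the same geometry, because the silyloxy branch outranks the epoxide branch. The epoxide oxygen is syn (threo) to both C5–O and C8–O.
Assumption: 2-(diphenoxyphosphoryl)acetic acid (17), 1-propynylmagnesium bromide solution and (−)-B-allyldiisopinocampheylborane solution are bought as catalogue reagents.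

Step 1
Reactants: 1 12-bromododecanoic acid
Product: 3 12-bromo-N-methoxy-N-methyldodecanamide, via acyl imidazolide 2 (not isolated)
Conditions: CDI, CH2Cl2, rt; then MeNH(OMe)·HCl, rt
Reagents that add atoms: N,O-dimethylhydroxylamine hydrochloride, CNOC.Cl
Why: Weinreb amide formation by acyl substitution through the acyl imidazolide is mild enough to leave the primary bromide alone and prepares a clean single addition of the alkynyl nucleophile.

Step 2
Reactants: 3 12-bromo-N-methoxy-N-methyldodecanamide
Product: 4 15-bromopentadec-2-yn-4-one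
Conditions: 1-propynylmagnesium bromide, THF, 0 °C; aq. NH4Cl
Reagents that add atoms: 1-propynylmagnesium bromide, CC#C[Mg]Br
Why: Weinreb ketone synthesis, in which the chelated tetrahedral adduct stops the addition at the ynone, and an alkynyl Grignard reagent does not displace a primary bromide without copper.

Step 3
Reactants: 4 15-bromopentadec-2-yn-4-one
Product: 5 (4S)-15-bromopentadec-2-yn-4-ol
Conditions: Ru[(S,S)-TsDPEN](p-cymene) (2 mol%), i-PrOH, rt
Reagents that add atoms: none
Why: Noyori asymmetric transfer hydrogenation of an alkynyl ketone, in which the (S,S)-catalyst delivers hydride to the face that gives the (S)-propargylic alcohol (the alkynyl group taking the place of the aryl group of the usual model) and so sets C8.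

Step 4
Reactants: 5 (4S)-15-bromopentadec-2-yn-4-ol
Product: 6 (4S)-15-bromo-4-(tert-butyldimethylsilyloxy)pentadec-2-yne
Conditions: TBSCl, imidazole, DMAP (cat.), CH2Cl2, rt
Reagents that add atoms: tert-butyldimethylsilyl chloride, CC(C)(C)[Si](C)(C)Cl
Why: Standard silylation of a secondary propargylic alcohol, run in CH2Cl2 so that imidazole does not alkylate the primary bromide.

Step 5
Reactants: 6 (4S)-15-bromo-4-(tert-butyldimethylsilyloxy)pentadec-2-yne; 7 (R)-propylene oxide
Product: 9 (2R,15S)-15-(tert-butyldimethylsilyloxy)octadec-16-yn-2-ol, via Grignard reagent 8 (not isolated)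
Conditions: Mg, THF, 45 °C; then CuI (10 mol%), 7, −40 → 0 °C; aq. NH4Cl
Reagents that add atoms: none
Why: Copper-catalysed Grignard opening of the terminal epoxide at its CH2 carbon (SN2) leaves the stereocentre of 7 untouched and carries it over as 21R, while the silyl ether and the internal alkyne are inert to the alkylmagnesium reagent.

Step 6
Reactants: 10 but-2-yn-1-ol
Product: 11 but-2-ynal
Conditions: MnO2, CH2Cl2, rt; filtration, used as a concentrated solution
Reagents that add atoms: none
Why: MnO2 oxidation of a propargylic alcohol stops at the ynal, and the volatile aldehyde is handled in solution.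

Step 7
Reactants: 11 but-2-ynal
Product: 13 (4S)-hept-1-en-5-yn-4-ol, via diisopinocampheylborinate ester 12 (not isolated)
Conditions: (−)-Ipc2B(allyl), Et2O, −78 °C; then NaOH, H2O2, 0 °C → rt
Reagents that add atoms: (−)-B-allyldiisopinocampheylborane, C=CCB([C@@H]1C[C@@H]2C[C@@H](C2(C)C)[C@H]1C)[C@@H]1C[C@@H]2C[C@@H](C2(C)C)[C@H]1C
Why: Brown allylboration through a chair Zimmerman–Traxler transition state, in which the (−)-Ipc2B reagent (from (+)-α-pinene) attacks the Si face of the aldehyde and, since propynyl outranks allyl, gives the (S)-carbinol that becomes C5.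

Step 8
Reactants: 13 (4S)-hept-1-en-5-yn-4-ol
Product: 14 (4S)-4-(tert-butyldimethylsilyloxy)hept-1-en-5-yne
Conditions: TBSCl, imidazole, DMF, rt
Reagents that add atoms: tert-butyldimethylsilyl chloride, CC(C)(C)[Si](C)(C)Cl
Why: Standard silylation of a secondary alcohol, which also makes the small fragment easy to separate from isopinocampheol.

Step 9
Reactants: 14 (4S)-4-(tert-butyldimethylsilyloxy)hept-1-en-5-yne
Product: 16 (3S)-3-(tert-butyldimethylsilyloxy)hex-4-ynal, via ozonide 15 (not isolated)
Conditions: O3, CH2Cl2, −78 °C (Sudan Red 7B end-point); then PPh3, −78 °C → rt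
Reagents that add atoms: ozone, [O-][O+]=O
Why: Ozonolysis with reductive work-up cleaves the terminal alkene, which cycloadds ozone far faster than the internal alkyne, to give the β-silyloxy aldehyde (C3) without touching the stereocentre.

Step 10
Reactants: 9 (2R,15S)-15-(tert-butyldimethylsilyloxy)octadec-16-yn-2-ol; 17 2-(diphenoxyphosphoryl)acetic acid
Product: 18 (2R,15S)-15-(tert-butyldimethylsilyloxy)octadec-16-yn-2-yl 2-(diphenoxyphosphoryl)acetate
Conditions: DCC, DMAP (cat.), CH2Cl2, 0 °C → rt
Reagents that add atoms: none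
Why: Steglich esterification acylates O21 with retention at C21 and installs C1–C2 together with the diaryl phosphonate needed for Z-olefination.

Step 11
Reactants: 18 (2R,15S)-15-(tert-butyldimethylsilyloxy)octadec-16-yn-2-yl 2-(diphenoxyphosphoryl)acetate; 16 (3S)-3-(tert-butyldimethylsilyloxy)hex-4-ynal
Product: 19 (2R,15S)-15-(tert-butyldimethylsilyloxy)octadec-16-yn-2-yl (2Z,5S)-5-(tert-butyldimethylsilyloxy)oct-2-en-6-ynoate
Conditions: NaH, THF, 0 °C; then 16, −78 → 0 °C
Reagents that add atoms: none
Why: Ando variant of the Horner–Wadsworth–Emmons reaction, in which the electron-poor diaryl phosphonate collapses quickly from the syn-oxaphosphetane to give the Z C2=C3 enoate, and the weakly basic anion at low temperature spares the β-silyloxy aldehyde from elimination.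

Step 12
Reactants: 19 (2R,15S)-15-(tert-butyldimethylsilyloxy)octadec-16-yn-2-yl (2Z,5S)-5-(tert-butyldimethylsilyloxy)oct-2-en-6-ynoate
Product: 20 22-membered (2Z)-enoate lactone with C6≡C7 cycloalkyne, 5,8-bis-TBS ether (5S,8S,21R)
Conditions: [Mo(≡C-C6H4-4-OMe)(OSiPh3)3] (10 mol%), 5 Å MS, toluene (2 mM), rt → 80 °C
Reagents that add atoms: none
Why: The molybdenum alkylidyne adds across one methyl-capped alkyne in a [2+2] cycloaddition to a metallacyclobutadiene and cycloreverts to a substrate-bound alkylidyne, which engages the second alkyne intramolecularly and releases the cycloalkyne, the net by-product being but-2-yne. The closest known reaction type is ring-closing alkyne metathesis of methyl-capped diynes to macrocyclic lactones with silanolate-ligated molybdenum alkylidynes. The 22-membered ring is closed by head-to-tail macrocyclisation of the ester-tethered diyne, the new C6≡C7 bond becoming endocyclic in a ring large enough to hold the linear C5–C6≡C7–C8 unit without strain. No stereocentre is formed: C5, C8 and C21 are spectators, and the Z C2=C3 geometry is kept because alkylidynes do not react with alkenes. The step needs alkyne-over-alkene chemoselectivity (inherent to the catalyst), ring closure over oligomerisation (high dilution, reversibility of oligomer formation and trapping of but-2-yne in the sieves) and intact propargylic C–O bonds (weakly Lewis-acidic silanolate ligands and robust TBS ethers).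

Step 13
Reactants: 20 22-membered (2Z)-enoate lactone with C6≡C7 cycloalkyne, 5,8-bis-TBS ether
Product: 21 (Z)-alkenylsilane with Si(OEt)3 on C7 and 22 its regioisomer with Si(OEt)3 on C6, carried on as a mixture
Conditions: [Cp*Ru(MeCN)3]PF6 (5 mol%), (EtO)3SiH, CH2Cl2, 0 °C → rt
Reagents that add atoms: triethoxysilane, CCO[SiH](OCC)OCC
Why: Ruthenium-catalysed trans-hydrosilylation adds H and Si anti across the alkyne so that C5 and C8 end up trans, and the regiochemistry is irrelevant because both silanes give the same alkene in step 14.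

Step 14
Reactants: 21 (Z)-alkenylsilane with Si(OEt)3 on C7; 22 (Z)-alkenylsilane with Si(OEt)3 on C6
Product: 23 22-membered (2Z,6E)-diene lactone, 5,8-bis-TBS ether (5S,8S,21R)
Conditions: AgF, THF/MeOH/H2O, rt, dark
Reagents that add atoms: none
Why: Silver-fluoride-mediated protodesilylation replaces the alkoxysilyl group by hydrogen with retention of alkene geometry, giving the E C6=C7 alkene under conditions that leave secondary TBS ethers and the lactone intact.

Step 15
Reactants: 23 22-membered (2Z,6E)-diene lactone, 5,8-bis-TBS ether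
Product: 24 22-membered (2Z)-enoate lactone with 6,7-trans-epoxide of target configuration, 5,8-bis-TBS ether
Conditions: Shi ketone (D-fructose-derived), Oxone, K2CO3, Bu4NHSO4, aq. Na2B4O7/Na2EDTA buffer, MeCN/DMM, 0 °C
Reagents that add atoms: potassium peroxymonosulfate (Oxone), [K+].[O-]S(=O)(=O)OO
Why: Shi asymmetric epoxidation by the chiral dioxirane through a spiro transition state, in which the D-fructose-derived ketone gives the (R,R)-type epoxide from E-1,2-disubstituted alkenes and so sets C6 and C7 under reagent control, while the electron-poor enoate is not oxidised.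

Step 16
Reactants: 24 22-membered (2Z)-enoate lactone with 6,7-trans-epoxide, 5,8-bis-TBS ether
Product: 25 CIML C, (2Z,5S,6R,7R,8S,21R)
Conditions: HF·pyridine, pyridine, THF, 0 °C → rt
Reagents that add atoms: none
Why: Fluoride cleavage of the two secondary TBS ethers under acidic, pyridine-buffered conditions, chosen to avoid base-induced Payne migration of the epoxy alcohols and attack of the freed C5 hydroxyl on C1.

Compound list
1 | 12-bromododecanoic acid | OC(=O)CCCCCCCCCCCBr | starting material
2 | 12-bromo-1-(imidazol-1-yl)dodecan-1-one (acyl imidazolide) | O=C(CCCCCCCCCCCBr)n1ccnc1 | intermediate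
3 | 12-bromo-N-methoxy-N-methyldodecanamide | CON(C)C(=O)CCCCCCCCCCCBr | intermediate
4 | 15-bromopentadec-2-yn-4-one | CC#CC(=O)CCCCCCCCCCCBr | intermediate
5 | (4S)-15-bromopentadec-2-yn-4-ol | BrCCCCCCCCCCC[C@H](O)C#CC | intermediate
6 | (4S)-15-bromo-4-(tert-butyldimethylsilyloxy)pentadec-2-yne | BrCCCCCCCCCCC[C@H](O[Si](C)(C)C(C)(C)C)C#CC | intermediate
7 | (R)-propylene oxide | C[C@@H]1CO1 | starting material
8 | Grignard reagent of 6, (12S)-12-(tert-butyldimethylsilyloxy)pentadec-13-yn-1-ylmagnesium bromide | Br[Mg]CCCCCCCCCCC[C@H](O[Si](C)(C)C(C)(C)C)C#CC | intermediate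
9 | (2R,15S)-15-(tert-butyldimethylsilyloxy)octadec-16-yn-2-ol | C[C@@H](O)CCCCCCCCCCCC[C@H](O[Si](C)(C)C(C)(C)C)C#CC | intermediate
10 | but-2-yn-1-ol | CC#CCO | starting material
11 | but-2-ynal | CC#CC=O | intermediate
12 | (4S)-hept-1-en-5-yn-4-yl diisopinocampheylborinate | C=CC[C@H](OB([C@@H]1C[C@@H]2C[C@@H](C2(C)C)[C@H]1C)[C@@H]1C[C@@H]2C[C@@H](C2(C)C)[C@H]1C)C#CC | intermediate
13 | (4S)-hept-1-en-5-yn-4-ol | C=CC[C@H](O)C#CC | intermediate
14 | (4S)-4-(tert-butyldimethylsilyloxy)hept-1-en-5-yne | C=CC[C@H](O[Si](C)(C)C(C)(C)C)C#CC | intermediate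
15 | ozonide of 14, 3-[(2S)-2-(tert-butyldimethylsilyloxy)pent-3-yn-1-yl]-1,2,4-trioxolane (mixture at the ring carbon) | C1(C[C@H](O[Si](C)(C)C(C)(C)C)C#CC)OCOO1 | intermediate
16 | (3S)-3-(tert-butyldimethylsilyloxy)hex-4-ynal | O=CC[C@H](O[Si](C)(C)C(C)(C)C)C#CC | intermediate
17 | 2-(diphenoxyphosphoryl)acetic acid | OC(=O)CP(=O)(Oc1ccccc1)Oc1ccccc1 | starting material
18 | (2R,15S)-15-(tert-butyldimethylsilyloxy)octadec-16-yn-2-yl 2-(diphenoxyphosphoryl)acetate | C[C@@H](OC(=O)CP(=O)(Oc1ccccc1)Oc1ccccc1)CCCCCCCCCCCC[C@H](O[Si](C)(C)C(C)(C)C)C#CC | intermediate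
19 | (2R,15S)-15-(tert-butyldimethylsilyloxy)octadec-16-yn-2-yl (2Z,5S)-5-(tert-butyldimethylsilyloxy)oct-2-en-6-ynoate (open-chain ester diyne) | C[C@@H](OC(=O)/C=C\C[C@H](O[Si](C)(C)C(C)(C)C)C#CC)CCCCCCCCCCCC[C@H](O[Si](C)(C)C(C)(C)C)C#CC | intermediate
20 | 22-membered (2Z)-enoate lactone with C6≡C7, 5,8-bis-TBS ether (5S,8S,21R) | C[C@@H]1CCCCCCCCCCCC[C@H](O[Si](C)(C)C(C)(C)C)C#C[C@@H](O[Si](C)(C)C(C)(C)C)C/C=C\C(=O)O1 | intermediate
21 | (Z)-alkenylsilane of 20 with Si(OEt)3 on C7 (C5 and C8 trans) | C[C@@H]1CCCCCCCCCCCC[C@H](O[Si](C)(C)C(C)(C)C)/C(=C/[C@@H](O[Si](C)(C)C(C)(C)C)C/C=C\C(=O)O1)[Si](OCC)(OCC)OCC | intermediate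
22 | (Z)-alkenylsilane of 20 with Si(OEt)3 on C6 (C5 and C8 trans) | C[C@@H]1CCCCCCCCCCCC[C@H](O[Si](C)(C)C(C)(C)C)/C=C(/[C@@H](O[Si](C)(C)C(C)(C)C)C/C=C\C(=O)O1)[Si](OCC)(OCC)OCC | intermediate
23 | 22-membered (2Z,6E)-diene lactone, 5,8-bis-TBS ether (5S,8S,21R) | C[C@@H]1CCCCCCCCCCCC[C@H](O[Si](C)(C)C(C)(C)C)/C=C/[C@@H](O[Si](C)(C)C(C)(C)C)C/C=C\C(=O)O1 | intermediate
24 | 22-membered (2Z)-enoate lactone, 6,7-trans-epoxide syn to both silyloxy groups, 5,8-bis-TBS ether (formally 5S,6S,7S,8S,21R) | C[C@@H]1CCCCCCCCCCCC[C@H](O[Si](C)(C)C(C)(C)C)[C@H]2O[C@@H]2[C@@H](O[Si](C)(C)C(C)(C)C)C/C=C\C(=O)O1 | intermediate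
25 | CIML C, (2Z,5S,6R,7R,8S,21R)-6,7-epoxy-5,8-dihydroxy 22-membered lactone | C[C@@H]1CCCCCCCCCCCC[C@H](O)[C@H]2O[C@@H]2[C@@H](O)C/C=C\C(=O)O1 | target

Total step count: 16. Longest linear sequence: 12 steps (steps 1–5 and 10–16, from 12-bromododecanoic acid).

Steps most likely to fail

Step 12 (ring-closing alkyne metathesis). Intermolecular metathesis may outrun ring closure and give oligomers, or the catalyst may stall at two α-branched, oxygen-bearing alkyne ends. The fallback sets out from diyne 19. Lindlar semihydrogenation (H2, Pd/CaCO3–Pb, quinoline, EtOAc) of both alkynes would give the bis-(Z)-propenyl tetraene F1. Ring-closing olefin metathesis of F1 (Grubbs second-generation catalyst, CH2Cl2, reflux, high dilution) would form C6=C7 with loss of but-2-ene. The E isomer is expected to dominate in a ring of this size, and the electron-poor Z-enoate should stay out of the reaction. This gives E-alkene 23 and rejoins the route before step 15, so steps 13 and 14 are skipped.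

Step 15 (Shi epoxidation). Oxygen transfer to an alkene that is shielded and deactivated by two allylic silyloxy groups may be slow, and facial selectivity may be poor if catalyst and substrate preferences are mismatched. The fallback sets out from alkene 23. Both TBS groups are removed first (HF·pyridine, pyridine, THF) to give the ene-diol F2, which is epoxidised with mCPBA (CH2Cl2, NaHCO3, 0 °C). Hydrogen-bond-directed delivery favours the threo epoxy alcohol, and because C5–C8 has local twofold symmetry both hydroxyls steer the peracid to the same face, the one the target needs. The threo preference of E-allylic alcohols is expected to be modest, so chromatographic removal of the minor epoxide is anticipated. This route arrives directly at 25 and bypasses steps 15 and 16.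

Step 16 (global desilylation). During the slow cleavage of two hindered secondary TBS ethers the epoxide may be opened by fluoride or migrate by a Payne-type shift, and the freed C5 hydroxyl may attack C1 with contraction to a six-membered lactone. The fallback changes the protecting groups before the epoxide exists. From alkene 23 the ene-diol F2 is made as above, where long fluoride exposure is harmless. It is re-silylated (TESCl, imidazole, CH2Cl2) to the bis-TES ether F3. Shi epoxidation under the conditions of step 15 then gives the bis-TES epoxide F4. The TES groups are removed by brief, fluoride-free acid methanolysis (PPTS, MeOH/CH2Cl2, 0 °C), which returns to the route at 25.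

Further compounds
F1 | step 12 | (2R,15S,16Z)-15-(tert-butyldimethylsilyloxy)octadec-16-en-2-yl (2Z,5S,6Z)-5-(tert-butyldimethylsilyloxy)octa-2,6-dienoate | C[C@@H](OC(=O)/C=C\C[C@H](O[Si](C)(C)C(C)(C)C)/C=C\C)CCCCCCCCCCCC[C@H](O[Si](C)(C)C(C)(C)C)/C=C\C
F2 | step 15 | 22-membered (2Z,6E)-diene lactone 5,8-diol (5S,8S,21R) | C[C@@H]1CCCCCCCCCCCC[C@H](O)/C=C/[C@@H](O)C/C=C\C(=O)O1
F3 | step 16 | 22-membered (2Z,6E)-diene lactone, 5,8-bis-TES ether (5S,8S,21R) | C[C@@H]1CCCCCCCCCCCC[C@H](O[Si](CC)(CC)CC)/C=C/[C@@H](O[Si](CC)(CC)CC)C/C=C\C(=O)O1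
F4 | step 16 | 22-membered (2Z)-enoate lactone, 6,7-trans-epoxide of target configuration, 5,8-bis-TES ether | C[C@@H]1CCCCCCCCCCCC[C@H](O[Si](CC)(CC)CC)[C@H]2O[C@@H]2[C@@H](O[Si](CC)(CC)CC)C/C=C\C(=O)O1
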